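**Retrosynthetic overview**
- The target quinone methide is taken back to a benzyl-protected 6-oxo catechol: the C6 ketone comes from hydroboration of a C6=C7 alkene, the C21 carbinol from a ring D ketone, and the 5β-H from equilibration next to C6=O.
- Ring D (C7–C8–C14–C4′–C21) is cut at C7–C21 and C21–C4′: a C7 alkenyl triflate, CO and the aryl-substituted C4′=C3′ alkene of ring E are joined by a carbonylative Heck spirocyclisation.
- Feature used: C21 is a lone carbon lodged between C7 of ring B and the quaternary spiro carbon C4′ common to rings D and E, and it lies on the face of ring E away from the cyclopropane methylene C6′, the face open to a metal-bound acyl group.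
- The triflate comes from a Suzuki coupling (C14–C4′) of a 14-bromo-7-oxoabietatriene made from carnosol (lactone carbon C20 reduced to CH3, C7 oxygen kept) with an alkenyl boronate made from (+)-sabinene.
- Ring order: rings A, B, C (carnosol) and ring E with its cyclopropane (sabinene) are bought; ring D is the only ring made, and it is made last.

Key step: step 11

Labels: abietane numbering C1–C20 for rings A, B, C. Ring E atoms carry primes: C1′ (isopropyl-bearing cyclopropane carbon), C2′, C3′, C4′ (carbon bonded to C14), C5′ (cyclopropane CH), C6′ (cyclopropane CH2). C21 is the carbon that comes from CO. α/β are the abietane faces, β being the face of the C10 methyl.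
Assumption: as is general for 4,4,10-trimethyl 6-ketones with an aromatic ring C, the A/B-cis (5β-H) ketone is taken to be the more stable C5 epimer; step 17 relies on it.
Remark: C7 is configurationally labile in the 6-ketones (α to C=O and benzylic) and is drawn there without configuration.

**Route**

Step 1
Reactants: 1 (+)-sabinene
Product: 3 sabina ketone [(1S,5R)-5-isopropylbicyclo[3.1.0]hexan-2-one], via ozonide 2 (not isolated)
Conditions: O3, CH2Cl2, −78 °C; then Me2S, −78 °C → rt
Reagents that add atoms: ozone, O=[O+][O-]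
Why: Ozonolysis with reductive work-up cleaves the exocyclic alkene to the ketone and formaldehyde, and neither the cyclopropane nor the two stereocentres take part.

Step 2
Reactants: 3 sabina ketone
Product: 5 5-isopropylbicyclo[3.1.0]hex-2-en-2-yl triflate (stereocentres of 1 kept), via potassium enolate 4 (not isolated)
Conditions: KN(SiMe3)2, THF, −78 °C; then PhNTf2, −78 → 0 °C
Reagents that add atoms: N-phenylbis(trifluoromethanesulfonimide), O=S(=O)(N(c1ccccc1)S(=O)(=O)C(F)(F)F)C(F)(F)F
Why: Enolate O-sulfonylation; only the C3′ methylene can be deprotonated because the other α-carbon is the cyclopropane bridgehead C5′, so a single enol triflate regioisomer should form.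

Step 3
Reactants: 5 alkenyl triflate
Product: 6 2-(5-isopropylbicyclo[3.1.0]hex-2-en-2-yl)-4,4,5,5-tetramethyl-1,3,2-dioxaborolane (stereocentres of 1 kept)
Conditions: B2pin2, PdCl2(PPh3)2 (3 mol%), PPh3 (6 mol%), KOPh, toluene, 50 °C
Reagents that add atoms: bis(pinacolato)diboron, CC1(C)OB(OC1(C)C)B1OC(C)(C)C(C)(C)O1
Why: Miyaura borylation of an alkenyl triflate; all bond changes occur at the sp2 carbon C4′, away from the cyclopropane bonds.

Step 4
Reactants: 7 carnosol
Product: 8 11,12-di-O-benzylcarnosol
Conditions: BnBr, Cs2CO3, nBu4NI (cat.), DMF, 50 °C, under N2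
Reagents that add atoms: benzyl bromide, BrCc1ccccc1
Why: Williamson etherification of both phenoxides; the lactone is inert to carbonate, and benzyl ethers survive every later step yet leave at the end by neutral hydrogenolysis.

Step 5
Reactants: 8 11,12-di-O-benzylcarnosol
Product: 9 14-bromo-11,12-di-O-benzylcarnosol
Conditions: NBS, MeCN, 0 °C → rt, in the dark
Reagents that add atoms: N-bromosuccinimide, O=C1CCC(=O)N1Br
Why: Electrophilic aromatic bromination at C14, the only unsubstituted position of ring C, activated para by the C11 ether oxygen.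

Step 6
Reactants: 9 14-bromo-11,12-di-O-benzylcarnosol
Product: 10 lactol 14-bromo-11,12-bis(benzyloxy)-7β,20-epoxyabieta-8,11,13-trien-20-ol (both C20 epimers)
Conditions: iBu2AlH, CH2Cl2, −78 °C; aq. KNaC4H4O6 work-up
Reagents that add atoms: none
Why: Partial lactone reduction; the aluminium hemiacetal of the bridged δ-lactone does not collapse until work-up, so reduction should stop at the lactol, and the C20 hemiacetal centre is of no stereochemical consequence.

Step 7
Reactants: 10 lactol
Product: 12 14-bromo-11,12-bis(benzyloxy)abieta-8,11,13-trien-7β-ol, via hydrazone 11 (not isolated)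
Conditions: N2H4·H2O, KOH, diethylene glycol, 130 °C then 195 °C
Reagents that add atoms: none
Why: Wolff–Kishner reduction in the Huang–Minlon variant: the lactol opens to the C20 aldehyde, whose hydrazone loses N2 under hot KOH to leave the C20 methyl, while the C7 alkoxide, the aryl benzyl ethers and the unactivated aryl bromide tolerate the base.

Step 8
Reactants: 12 7β-alcohol
Product: 13 14-bromo-11,12-bis(benzyloxy)abieta-8,11,13-trien-7-one
Conditions: Dess–Martin periodinane, CH2Cl2, rt
Reagents that add atoms: none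
Why: Dess–Martin oxidation of the secondary benzylic alcohol to the aryl ketone.

Step 9
Reactants: 13 bromo ketone; 6 alkenyl boronate
Product: 14 11,12-bis(benzyloxy)-14-(5-isopropylbicyclo[3.1.0]hex-2-en-2-yl)abieta-8,11,13-trien-7-one (new C14–C4′ bond; ring E stereocentres as in 1)
Conditions: Pd(OAc)2 (5 mol%), SPhos (10 mol%), K3PO4, toluene/H2O, 90 °C
Reagents that add atoms: none
Why: Suzuki–Miyaura coupling of a di-ortho-substituted aryl bromide, for which a bulky biaryl dialkylphosphine is the usual ligand, with oxidative addition helped by the ortho acyl group; no stereocentre is formed.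

Step 10
Reactants: 14 coupled ketone
Product: 16 11,12-bis(benzyloxy)-14-(5-isopropylbicyclo[3.1.0]hex-2-en-2-yl)abieta-6,8,11,13-tetraen-7-yl triflate (5α-H), via potassium enolate 15 (not isolated)
Conditions: KN(SiMe3)2, THF, −78 °C; then PhNTf2, −78 → 0 °C
Reagents that add atoms: N-phenylbis(trifluoromethanesulfonimide), O=S(=O)(N(c1ccccc1)S(=O)(=O)C(F)(F)F)C(F)(F)F
Why: Enolate O-sulfonylation; the ketone has α-hydrogens only at C6, so the C6=C7 alkenyl triflate is the only possible product.

Step 11
Reactants: 16 alkenyl triflate; 17 carbon monoxide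
Product: 18 spiro dienone (ring D closed through C21; C21 ketone; C6=C7 and C2′=C3′ alkenes; spiro C4′ with C14 syn and C21 anti to C6′; 5α-H; 11,12-bis(benzyloxy))
Conditions: Pd(OAc)2 (10 mol%), 1,3-bis(diphenylphosphino)propane (12 mol%), CO (1 atm), 1,2,2,6,6-pentamethylpiperidine, MeCN/toluene, 4 Å MS, 80 °C
Reagents that add atoms: carbon monoxide (17), [C-]#[O+]
Why: Zerovalent palladium formed in situ inserts into the C7–OTf bond, and CO insertion, which outruns direct carbopalladation because that would need a four-membered ring or a 5-endo closure, gives the cationic acylpalladium at C21. This species adds syn across C4′=C3′ with C21 bonding to the aryl-bearing C4′, a 5-exo-trig acylpalladation that closes ring D and makes the C7–C21 and C21–C4′ bonds in one operation. The alkylpalladium left at C3′ has syn β-hydrogens only on C2′, so β-hydride elimination gives the C2′=C3′ alkene, and the hindered amine takes up the palladium hydride before it can re-add toward the cyclopropane. The closest known reaction type is the carbonylative Heck (cyclic acylpalladation) of alkenyl halides and triflates carrying a 1,4-related alkene, which is known to give cyclopentenones with quaternary centres. The new stereocentre C4′ is set by the cyclopropane: rotation about C14–C4′ lets C21 reach either face of ring E, the C6′ methylene blocks one of them, and addition anti to C6′ leaves C14 syn to C6′ and C5′ on the α face, as in the target. The step needs 5-exo over 6-endo addition and CO insertion before cyclisation; the peri relation of C7 and C14 holds C21 within reach of C4′ only, and 1 atm of CO is enough to intercept the alkenylpalladium.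

Step 12
Reactants: 18 spiro dienone
Product: 19 spiro enone (18 with ring E saturated at C2′–C3′)
Conditions: KO2C–N=N–CO2K (dipotassium azodicarboxylate), AcOH, MeOH/CH2Cl2, 0 °C → rt
Reagents that add atoms: none
Why: Diimide reduction; concerted syn transfer of H2 to the strained cis-disubstituted C2′=C3′ alkene should be much faster than to the trisubstituted conjugated C6=C7 alkene, and unlike catalytic hydrogenation it cannot open the cyclopropane or cleave benzyl ethers.

Step 13
Reactants: 19 spiro enone
Product: 20 21α-allylic alcohol (C21–OH on the α face beside C5′; C21–H β)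
Conditions: NaBH4, CeCl3·7H2O, MeOH/THF, −40 → 0 °C
Reagents that add atoms: none
Why: Luche reduction gives 1,2-addition to the enone, and hydride should approach C21 from the β face beside the C3′ methylene because the α face is screened by the C5′ methine hydrogen with the cyclopropane behind it, which sets the C21 hydroxyl α.

Step 14
Reactants: 20 allylic alcohol
Product: 22 21α-benzyl ether (11,12,21-tris(benzyloxy); C6=C7 alkene), via sodium alkoxide 21 (not isolated)
Conditions: NaH, THF, 0 °C; then BnBr, nBu4NI (cat.), 0 °C → rt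
Reagents that add atoms: benzyl bromide, BrCc1ccccc1
Why: Williamson etherification with retention at C21; the ether keeps C21–OH out of the oxidation in step 16 and prevents retro-aldol opening of ring D once the C6 ketone is present.

Step 15
Reactants: 22 tribenzyl ether
Product: 24 6α-alcohol (6α-OH; 7α-H; 5α-H; 11,12,21-tris(benzyloxy)), via alkylborane 23 (not isolated)
Conditions: BH3·THF, THF, 0 °C → rt; then aq. NaOH, H2O2, 0 °C → rt
Reagents that add atoms: hydrogen peroxide, OO
Why: Hydroboration–oxidation; boron goes to C6, the only alkene carbon bearing hydrogen, and hydrogen to the fully substituted benzylic C7 by syn addition, expected on the α face away from the C19 and C20 methyls; the C6 and C7 configurations are not carried into the target.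

Step 16
Reactants: 24 6α-alcohol
Product: 25 6-ketone with 5α-H (A/B trans; 11,12,21-tris(benzyloxy))
Conditions: Dess–Martin periodinane, pyridine, CH2Cl2, 0 °C → rt
Reagents that add atoms: none
Why: Dess–Martin oxidation of the secondary alcohol under buffered, near-neutral conditions that the resulting β-benzyloxy ketone should tolerate.

Step 17
Reactants: 25 trans 6-ketone
Product: 26 6-ketone with 5β-H (A/B cis)
Conditions: NaOMe (0.2 equiv), MeOH/THF, 0 °C, followed to equilibrium; AcOH quench
Reagents that add atoms: none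
Why: Base-mediated keto–enol equilibration at C5; the cis-fused ketone should dominate because the syn-axial C19/C20 methyl interaction and the clash of the equatorial C18 methyl with the C6 carbonyl are relieved, so C5 is set under thermodynamic control.

Step 18
Reactants: 26 cis 6-ketone
Product: 27 catechol 11,12,21α-trihydroxy-6-ketone (5β-H)
Conditions: H2 (1 atm), Pd(OH)2/C, EtOAc/MeOH, rt; used at once
Reagents that add atoms: none
Why: Hydrogenolysis of the two aryl benzyl ethers and the secondary benzyl ether under neutral conditions that should leave the β-hydroxy ketone and the alkyl-substituted cyclopropane intact.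

Step 19
Reactants: 27 catechol
Product: 28 target quinone methide CNP0178265.2
Conditions: Ag2O, Na2SO4, Et2O, rt
Reagents that add atoms: none
Why: Ag2O oxidises the catechol to the ortho-quinone, which tautomerises through its acidic C7 hydrogen to the 11-hydroxy-12-oxo quinone methide conjugated with the C6 ketone, the oxidation that turns 6-oxo-11,12-dihydroxyabietatrienes into taxodione-type quinone methides; the secondary C21 alcohol is not oxidised.

**Compound list**
1 | (+)-sabinene [(1R,5R)-thuj-4(10)-ene] | C=C1CC[C@]2(C(C)C)C[C@@H]21 | starting material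
2 | sabinene ozonide (1,2,4-trioxolane spiro at C4′; both spiro epimers) | C1OC2(OO1)CC[C@]3(C(C)C)C[C@@H]32 | intermediate
3 | sabina ketone, (1S,5R)-5-isopropylbicyclo[3.1.0]hexan-2-one | O=C1CC[C@]2(C(C)C)C[C@@H]21 | intermediate
4 | potassium enolate of 3 (enolised toward C3′) | [K+].[O-]C1=CC[C@]2(C(C)C)C[C@@H]21 | intermediate
5 | 5-isopropylbicyclo[3.1.0]hex-2-en-2-yl triflate (stereocentres of 1) | O=S(=O)(OC1=CC[C@]2(C(C)C)C[C@@H]21)C(F)(F)F | intermediate
6 | 2-(5-isopropylbicyclo[3.1.0]hex-2-en-2-yl)-4,4,5,5-tetramethyl-1,3,2-dioxaborolane (stereocentres of 1) | CC1(C)OB(C2=CC[C@]3(C(C)C)C[C@@H]32)OC1(C)C | intermediate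
7 | carnosol (11,12-dihydroxyabieta-8,11,13-trien-20,7β-olide; 5α-H) | CC(C)c1cc2[C@@H]3C[C@H]4C(C)(C)CCC[C@]4(C(=O)O3)c2c(O)c1O | starting material
8 | 11,12-di-O-benzylcarnosol | CC(C)c1cc2[C@@H]3C[C@H]4C(C)(C)CCC[C@]4(C(=O)O3)c2c(OCc2ccccc2)c1OCc1ccccc1 | intermediate
9 | 14-bromo-11,12-di-O-benzylcarnosol | CC(C)c1c(Br)c2[C@@H]3C[C@H]4C(C)(C)CCC[C@]4(C(=O)O3)c2c(OCc2ccccc2)c1OCc1ccccc1 | intermediate
10 | 14-bromo-11,12-bis(benzyloxy)-7β,20-epoxyabieta-8,11,13-trien-20-ol (lactol; both C20 epimers) | CC(C)c1c(Br)c2[C@@H]3C[C@H]4C(C)(C)CCC[C@]4(C(O)O3)c2c(OCc2ccccc2)c1OCc1ccccc1 | intermediate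
11 | 14-bromo-11,12-bis(benzyloxy)-7β-hydroxyabieta-8,11,13-trien-20-al hydrazone | CC(C)c1c(Br)c2[C@@H](O)C[C@H]3C(C)(C)CCC[C@]3(C=NN)c2c(OCc2ccccc2)c1OCc1ccccc1 | intermediate
12 | 14-bromo-11,12-bis(benzyloxy)abieta-8,11,13-trien-7β-ol (5α-H) | CC(C)c1c(Br)c2[C@@H](O)C[C@H]3C(C)(C)CCC[C@]3(C)c2c(OCc2ccccc2)c1OCc1ccccc1 | intermediate
13 | 14-bromo-11,12-bis(benzyloxy)abieta-8,11,13-trien-7-one | CC(C)c1c(Br)c2C(=O)C[C@H]3C(C)(C)CCC[C@]3(C)c2c(OCc2ccccc2)c1OCc1ccccc1 | intermediate
14 | 11,12-bis(benzyloxy)-14-(5-isopropylbicyclo[3.1.0]hex-2-en-2-yl)abieta-8,11,13-trien-7-one | CC(C)c1c(C2=CC[C@]3(C(C)C)C[C@@H]32)c2C(=O)C[C@H]3C(C)(C)CCC[C@]3(C)c2c(OCc2ccccc2)c1OCc1ccccc1 | intermediate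
15 | potassium C6-enolate of 14 | CC(C)c1c(C2=CC[C@]3(C(C)C)C[C@@H]32)c2C([O-])=C[C@H]3C(C)(C)CCC[C@]3(C)c2c(OCc2ccccc2)c1OCc1ccccc1.[K+] | intermediate
16 | 11,12-bis(benzyloxy)-14-(5-isopropylbicyclo[3.1.0]hex-2-en-2-yl)abieta-6,8,11,13-tetraen-7-yl triflate (key-step precursor) | CC(C)c1c(C2=CC[C@]3(C(C)C)C[C@@H]32)c2C(OS(=O)(=O)C(F)(F)F)=C[C@H]3C(C)(C)CCC[C@]3(C)c2c(OCc2ccccc2)c1OCc1ccccc1 | intermediate
17 | carbon monoxide | [C-]#[O+] | starting material
18 | spiro dienone: ring D closed, C21 ketone, C6=C7 and C2′=C3′ alkenes, C14 syn to C6′ at spiro C4′, 5α-H (key-step product) | CC(C)c1c2c3C(=C[C@H]4C(C)(C)CCC[C@]4(C)c3c(OCc3ccccc3)c1OCc1ccccc1)C(=O)[C@]21C=C[C@]2(C(C)C)C[C@@H]21 | intermediate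
19 | spiro enone: 18 with ring E saturated | CC(C)c1c2c3C(=C[C@H]4C(C)(C)CCC[C@]4(C)c3c(OCc3ccccc3)c1OCc1ccccc1)C(=O)[C@]21CC[C@]2(C(C)C)C[C@@H]21 | intermediate
20 | 21α-allylic alcohol (OH α, H β at C21) | CC(C)c1c2c3C(=C[C@H]4C(C)(C)CCC[C@]4(C)c3c(OCc3ccccc3)c1OCc1ccccc1)[C@@H](O)[C@]21CC[C@]2(C(C)C)C[C@@H]21 | intermediate
21 | sodium alkoxide of 20 | CC(C)c1c2c3C(=C[C@H]4C(C)(C)CCC[C@]4(C)c3c(OCc3ccccc3)c1OCc1ccccc1)[C@@H]([O-])[C@]21CC[C@]2(C(C)C)C[C@@H]21.[Na+] | intermediate
22 | 21α-benzyl ether of 20 | CC(C)c1c2c3C(=C[C@H]4C(C)(C)CCC[C@]4(C)c3c(OCc3ccccc3)c1OCc1ccccc1)[C@@H](OCc1ccccc1)[C@]21CC[C@]2(C(C)C)C[C@@H]21 | intermediate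
23 | C6 alkylborane of 22 (6α-BH2, 7α-H) | CC(C)c1c2c3[C@H]([C@H](B)[C@H]4C(C)(C)CCC[C@]4(C)c3c(OCc3ccccc3)c1OCc1ccccc1)[C@@H](OCc1ccccc1)[C@]21CC[C@]2(C(C)C)C[C@@H]21 | intermediate
24 | 6α-alcohol (6α-OH, 7α-H, 5α-H; 11,12,21-tris(benzyloxy)) | CC(C)c1c2c3[C@H]([C@H](O)[C@H]4C(C)(C)CCC[C@]4(C)c3c(OCc3ccccc3)c1OCc1ccccc1)[C@@H](OCc1ccccc1)[C@]21CC[C@]2(C(C)C)C[C@@H]21 | intermediate
25 | 6-ketone, 5α-H (A/B trans), C7 labile | CC(C)c1c2c3C(C(=O)[C@H]4C(C)(C)CCC[C@]4(C)c3c(OCc3ccccc3)c1OCc1ccccc1)[C@@H](OCc1ccccc1)[C@]21CC[C@]2(C(C)C)C[C@@H]21 | intermediate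
26 | 6-ketone, 5β-H (A/B cis), C7 labile | CC(C)c1c2c3C(C(=O)[C@@H]4C(C)(C)CCC[C@]4(C)c3c(OCc3ccccc3)c1OCc1ccccc1)[C@@H](OCc1ccccc1)[C@]21CC[C@]2(C(C)C)C[C@@H]21 | intermediate
27 | catechol: 11,12,21α-trihydroxy-6-ketone, 5β-H, C7 labile | CC(C)c1c2c3C(C(=O)[C@@H]4C(C)(C)CCC[C@]4(C)c3c(O)c1O)[C@@H](O)[C@]21CC[C@]2(C(C)C)C[C@@H]21 | intermediate
28 | CNP0178265.2 | CC(C)C1=C2C3=C(C(=O)[C@@H]4C(C)(C)CCC[C@]4(C)C3=C(O)C1=O)[C@@H](O)[C@]21CC[C@]2(C(C)C)C[C@@H]21 | target

**Totals**
Total step count: 19. Longest linear sequence: 16 steps (7 to 28, steps 4–19); the sabinene arm adds 3 steps and joins at step 9.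

**Steps most likely to fail**

Step 11. Insertion of the trisubstituted ring E alkene into the acyl–palladium bond may be too slow at the fully substituted C4′, so the acylpalladium is drained by hydrolysis or decarbonylation. Alternatively, the palladium hydride released after β-hydride elimination may re-add to the new vinylcyclopropane and open the three-membered ring. In the fallback the acyl carbon is delivered as a radical. Setting out from 16, hydroxycarbonylation (Pd(OAc)2, 1,3-bis(diphenylphosphino)propane, CO, KOAc, DMF/H2O) gives the C7 carboxylic acid F1, and (PhSe)2/PBu3 converts it into the phenyl selenoester F2. Bu3SnH/AIBN in benzene at 80 °C then generates the C21 acyl radical, which should close ring D by 5-exo-trig addition to C4′ on the face anti to C6′. The secondary C3′ radical is not adjacent to the cyclopropane and takes hydrogen from the stannane, so the sequence comes back to the route at 19 and step 12 is not needed.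

Step 17. C7–H is much more acidic than C5–H, and the C7 enolate may expel the C21 benzyloxy group (E1cB) faster than C5 equilibrates, which would destroy the C21 stereocentre. In the fallback C7 is blocked during the equilibration. Setting out from 25, the kinetic C7 enolate (LiN(SiMe3)2, THF, −78 °C, where alkoxide expulsion is slow) is sulfenylated with PhSSO2Ph to the 7-phenylthio ketone F3, which can enolise only toward C5. DBU in toluene then equilibrates C5 to give the 5β-H 7-phenylthio ketone F4, and SmI2 in THF/MeOH at −78 °C removes the sulfur reductively, returning to the route at 26.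

Step 13. Facial selectivity of hydride addition at C21 may be poor, because the two faces differ only by the C5′ methine against the C3′ methylene, and a mixture of C21 epimers would result. The fallback replaces substrate control by reagent control. Setting out from 19, Corey–Bakshi–Shibata reduction with catecholborane and the antipode of 2-methyl-CBS-oxazaborolidine that delivers hydride to the β face (both antipodes are commercial and would be compared) comes back to the route at 20. No new compound is formed (F0).

Further compounds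
F1 | step 11 | 11,12-bis(benzyloxy)-14-(5-isopropylbicyclo[3.1.0]hex-2-en-2-yl)abieta-6,8,11,13-tetraene-7-carboxylic acid | CC(C)c1c(C2=CC[C@]3(C(C)C)C[C@@H]32)c2C(C(=O)O)=C[C@H]3C(C)(C)CCC[C@]3(C)c2c(OCc2ccccc2)c1OCc1ccccc1
F2 | step 11 | Se-phenyl selenoester of F1 | CC(C)c1c(C2=CC[C@]3(C(C)C)C[C@@H]32)c2C(C(=O)[Se]c3ccccc3)=C[C@H]3C(C)(C)CCC[C@]3(C)c2c(OCc2ccccc2)c1OCc1ccccc1
F3 | step 17 | 7-phenylthio derivative of 25 (5α-H; C7 configuration not assigned) | CC(C)c1c2c3C(Sc4ccccc4)(C(=O)[C@H]4C(C)(C)CCC[C@]4(C)c3c(OCc3ccccc3)c1OCc1ccccc1)[C@@H](OCc1ccccc1)[C@]21CC[C@]2(C(C)C)C[C@@H]21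
F4 | step 17 | 7-phenylthio ketone with 5β-H (C7 configuration not assigned) | CC(C)c1c2c3C(Sc4ccccc4)(C(=O)[C@@H]4C(C)(C)CCC[C@]4(C)c3c(OCc3ccccc3)c1OCc1ccccc1)[C@@H](OCc1ccccc1)[C@]21CC[C@]2(C(C)C)C[C@@H]21
F0 | step 13 | none | none
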